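Conventions: atoms are numbered as in a tetralin (C1 carries CH2OAc, C4 the side chain, C4a/C8a are the fusion carbons, C6 carries CO2H, C8 carries OH); C11 is the side-chain stereocentre; ring A is the aromatic ring and ring B the saturated one. Compound numbers are those of the steps and the compound list.

Assumption: commercial (S)-citronellal is not enantiopure, so the diastereomers that its minor enantiomer produces are expected to be removed by chromatography at the auxiliary-bearing intermediates 10 and 13.

## Analysis of the target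

The target is a 1,4-disubstituted tetralin whose aromatic ring A carries a hydroxyl at C8 and a carboxylic acid at C6, and whose saturated ring B carries CH2OAc at C1 and a 6-methylhept-5-en-2-yl chain at C4. There are three stereocentres: C1 (R) and C4 (S), which are 1,4-trans across ring B, and C11 (S), which is exocyclic and vicinal to C4. C1 and C4 are both benzylic, and the C4/C11 pair cannot be relayed through any ring, so it has to be set by acyclic control. The sensitive groups are the trisubstituted alkene (acid, electrophiles, hydrogenation), the free phenol, and a primary acetate that must coexist with a free phenol and a free acid, so it has to be introduced last. The hard points are the remote 1,4 relationship, the C4/C11 diad next to an arene, and a ring A pattern (OH flanked by the fusion carbon, carboxyl meta to it) that electrophilic substitution on a tetralin does not deliver. The strategy rests on that pattern: C8–OH ortho to C8a and meta to C6–CO2H, with C5 and C7 unsubstituted, is what a 2-alkylfuran-4-carboxylate and a terminal alkyne give on cycloisomerisation. The furan carbons become C4a, C5, C6 and C7, the alkyne carbons become C8a and C8, and the furan oxygen ends on C8. Both rings can therefore be closed last, from an open chain in which all three stereocentres are already in place.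

## Retrosynthetic reasoning

End game. Target 29 is traced back to hydroxy acid 26 through diacetate 28. The acetate is put on after ester hydrolysis, because hydroxide would not spare it. The phenol is freed again at the very end, because an aryl acetate is far more labile than an alkyl acetate. Acid 26 comes from silyl ether methyl ester 24 by desilylation and saponification.

Key disconnection. In 24 the C4a–C8a bond (ring B) and the C7–C8 bond (ring A) are cut and the C8 oxygen is returned to a furan, which gives furan-yne 22. Cutting here removes both rings at once and leaves an acyclic chain whose stereocentres can be set independently. The forward reaction has to make the ester-bearing furan attack a gold-activated alkyne through a six-membered transition state and then open the arene oxide so that oxygen stays on C8.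

Alkyne and C1. The terminal alkyne of 22 is cut at C8a≡C8 back to aldehyde 21 (one-carbon homologation). Aldehyde 21 comes from acetal 20, and through alcohol 19 from imide 18. In 18 the C1–C8a bond is cut: the future alkyne carbon is introduced as a one-carbon electrophile at the formyl oxidation level onto the enolate of imide 17, with the auxiliary fixing C1. The acyl carbon of 17 becomes the CH2O carbon. This assignment of the two arms makes the (S)-auxiliary deliver (R)-C1.

Two-carbon extension. Imide 17 is cut at C1–C2 (as the C1=C2 alkene of 16) into aldehyde 15 and ylide 4. A Wittig reaction followed by conjugate reduction installs C1 and C8a together with the auxiliary, which avoids an ester-to-acid-to-imide detour that the furoate ester would not survive selectively. Aldehyde 15 comes from alcohol 14.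

C4. Alcohol 14 comes from imide 13, in which the C4–furan bond is cut. The furyl group of bromide 11 is delivered, as its magnesium/copper derivative via 12, to the β-carbon of enoyl imide 10 under auxiliary control. C4 is the only centre that needs an aryl-type nucleophile, and a β-position of an N-enoyl oxazolidinone is the most dependable place to put it.

C11 and the side chain. Enoyl imide 10 is cut at its C=C into ylide 4a and aldehyde 9. Aldehyde 9 is (S)-citronellal 5 less its aldehyde carbon, removed through diol 8 by α-oxygenation (6, 7) and glycol cleavage. C11 and the complete homoprenyl chain are thus bought, and the stereocentre is never enolisable except in 9, which is used without isolation.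

Reagent. Ylide 4 is made from oxazolidinone 1 through bromoacetyl imide 2 and phosphonium salt 3. Ylide 4a, which carries the auxiliary for step 6, is made in the same way from 1a, whichever enantiomer of 4-benzyloxazolidin-2-one leads to (S)-C4 in that step.

## Alternatives that were turned down

Alternative 1: Ring B is cut at C3–C4 and a boron is placed on C11. The open-chain precursor is bromide A1, which carries the C1 stereocentre, a primary bromide on C3 and an (E)-propenyl group on the arene. A chiral bisphosphine–copper boryl species adds syn across the propenyl group (boron to C11, copper to benzylic C4), and the benzylic copper displaces the bromide to close ring B, giving boronate A2.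
- For: it sets C4 and C11 in one catalytic enantioselective event together with ring B, it needs no chiral pool, and the arene is bought, so the position of the phenol is never in doubt. On these points it is stronger than the chosen route.
- Against: A2 lacks the C6 carboxyl and six carbons of the side chain. The boron must be exchanged for the homoprenyl chain by a stereospecific sp3–sp3 bond formation at a hindered secondary centre, and C6 must then be carboxylated on an arene where only sterics can guide the reagent. A six-membered closure by a benzylic copper onto an unactivated primary bromide also has to outrun protodecupration, and the existing C1 centre may be mismatched with the catalyst.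
- Comparison: the chosen strategy has the whole skeleton, carboxyl and side chain included, in place before the rings close, and only protecting-group operations follow.

Alternative 2: Ring B is cut at C1–C8a. The enamine of aryl pentanal A3 with a chiral imidazolidinone is oxidised at a carbon anode to a radical cation whose α-carbon attacks the methoxy-arene ortho to the methoxy group, giving aldehyde A4.
- For: it is the shortest path to a tetralin, it forms ring B and C1 in one catalytic step without a metal, and the aldehyde carbon is already the CH2OAc carbon.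
- Against: the ring can also close para to the methoxy group, which is the less hindered site. The trisubstituted alkene and the electron-rich arene are themselves oxidisable at the potentials needed. The product is an α-aryl aldehyde that epimerises at C1. The electrochemical variant of this α-arylation is not established on such substrates. A4 again lacks the C6 carboxyl and needs a late aryl methyl ether cleavage next to the alkene.
- Comparison: it is shorter up to the ring closure, but the chosen route gets oxygenation and carboxylation of ring A by construction and sets C1 by a reaction with a predictable facial sense.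

Alternative 3: The C4–C4a bond is cut by a 1,2-shift. Under a Lewis acid, spirodienone A5 (carbonyl at C8, spiro carbon C8a) undergoes a dienone–phenol rearrangement in which C4 migrates to C4a, expanding the cyclopentane to ring B and aromatising ring A to give A6.
- For: A6 is the triisopropylsilyl analogue of 24 with the ester in place, aromatisation is strongly downhill, and the oxygen position is fixed by the carbonyl. On certainty of the phenol position it is at least as good as the chosen route.
- Against: A5 needs a quaternary spiro centre flanked by the C1 and C4 stereocentres, built only to be destroyed. C1 can migrate instead of C4, which gives a constitutional isomer. The Lewis acid endangers the trisubstituted alkene. A 2,4-cyclohexadienone of this kind tends to dimerise.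
- Comparison: the end game is the same, but the chosen precursor is an acyclic chain made by auxiliary chemistry, with no quaternary centre and no migratory competition.

Key step: step 15

## Route

Step 1
Reactants: 1 (S)-4-benzyloxazolidin-2-one
Product: 2 (S)-4-benzyl-3-(2-bromoacetyl)oxazolidin-2-one
Conditions: n-BuLi, THF, −78 °C; BrCH2COBr, −78 → 0 °C
Reagents that add atoms: bromoacetyl bromide, BrCC(Br)=O
Why: N-acylation of the lithiated oxazolidinone; the nitrogen anion attacks the acyl bromide carbon much faster than the alkyl bromide.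

Step 2
Reactants: 2 (S)-4-benzyl-3-(2-bromoacetyl)oxazolidin-2-one
Product: 4 (S)-4-benzyl-3-[(triphenylphosphoranylidene)acetyl]oxazolidin-2-one, via phosphonium bromide 3 (not isolated)
Conditions: PPh3, toluene, rt; then aq. Na2CO3, CH2Cl2, 0 °C
Reagents that add atoms: triphenylphosphine, c1ccc(cc1)P(c1ccccc1)c1ccccc1
Why: SN2 quaternisation of the phosphine by the α-bromo imide, then deprotonation of the very acidic phosphonium methylene by carbonate gives the imide-stabilised Wittig ylide without cleaving the imide.

Step 3
Reactants: 5 (S)-citronellal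
Product: 7 (2R,3S)-3,7-dimethyl-2-[(phenylamino)oxy]oct-6-en-1-ol, via aminooxy aldehyde 6 (not isolated)
Conditions: PhNO, L-proline (20 mol %), CHCl3, 0 °C; then NaBH4, EtOH, 0 °C
Reagents that add atoms: nitrosobenzene, O=Nc1ccccc1
Why: Proline-enamine catalysed O-selective nitroso aldol reaction (α-aminoxylation) oxygenates C2 of citronellal, and immediate borohydride reduction stops epimerisation and dimerisation. The new C2 centre (R expected from L-proline) is excised in step 5, and the C3 centre, the future C11, is not touched.

Step 4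
Reactants: 7 (2R,3S)-3,7-dimethyl-2-[(phenylamino)oxy]oct-6-en-1-ol
Product: 8 (2R,3S)-3,7-dimethyloct-6-ene-1,2-diol
Conditions: Zn, AcOH, THF, rt
Reagents that add atoms: none
Why: Reductive cleavage of the weak N–O bond by zinc in acetic acid; the alkene is inert to these conditions.

Step 5
Reactants: 8 (2R,3S)-3,7-dimethyloct-6-ene-1,2-diol, 4a 4-benzyl-3-[(triphenylphosphoranylidene)acetyl]oxazolidin-2-one (single enantiomer, chosen for the C4 configuration set in step 6)
Product: 10 4-benzyl-3-[(2E,4S)-4,8-dimethylnona-2,7-dienoyl]oxazolidin-2-one, via aldehyde 9 (not isolated)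
Conditions: NaIO4, CH2Cl2/H2O, 0 °C → rt; organic layer separated and dried, then 4a, rt → 40 °C
Reagents that add atoms: none
Why: Periodate glycol cleavage removes the former aldehyde carbon as formaldehyde (left in the water layer) under near-neutral conditions, so the α-stereocentre of volatile aldehyde 9 is not enolised. The base-free Wittig reaction with stabilised ylide 4a should be E-selective and installs the auxiliary directly.

Step 6
Reactants: 11 methyl 5-bromofuran-3-carboxylate, 10 4-benzyl-3-[(2E,4S)-4,8-dimethylnona-2,7-dienoyl]oxazolidin-2-one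
Product: 13 methyl 5-[(3S,4S)-1-(4-benzyl-2-oxooxazolidin-3-yl)-4,8-dimethyl-1-oxonon-7-en-3-yl]furan-3-carboxylate, via furylmagnesium chloride 12 (not isolated)
Conditions: i-PrMgCl·LiCl, THF, −40 °C; CuBr·SMe2, Me2S, −40 °C; then 10, −40 → −10 °C; aq. NH4Cl
Reagents that add atoms: none
Why: Bromine–magnesium exchange at low temperature tolerates the ester, and copper-mediated conjugate addition of (hetero)aryl Grignard reagents to N-enoyl oxazolidinones is a known reaction type. Magnesium chelates the two imide carbonyls in the syn-s-cis conformer and the furyl group enters anti to the benzyl group, with the auxiliary enantiomer chosen to set C4 as (S); minor diastereomers are removed here by chromatography.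

Step 7
Reactants: 13 methyl 5-[(3S,4S)-1-(4-benzyl-2-oxooxazolidin-3-yl)-4,8-dimethyl-1-oxonon-7-en-3-yl]furan-3-carboxylate
Product: 14 methyl 5-[(3S,4S)-1-hydroxy-4,8-dimethylnon-7-en-3-yl]furan-3-carboxylate
Conditions: NaBH4, THF/H2O, 0 °C → rt
Reagents that add atoms: none
Why: Borohydride in wet THF reduces the activated exocyclic imide carbonyl to the primary alcohol and releases auxiliary 1a for recovery, while the conjugated furoate ester is not reduced.

Step 8
Reactants: 14 methyl 5-[(3S,4S)-1-hydroxy-4,8-dimethylnon-7-en-3-yl]furan-3-carboxylate, 4 (S)-4-benzyl-3-[(triphenylphosphoranylidene)acetyl]oxazolidin-2-one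
Product: 16 methyl 5-[(2E,5S,6S)-1-[(S)-4-benzyl-2-oxooxazolidin-3-yl]-6,10-dimethyl-1-oxoundeca-2,9-dien-5-yl]furan-3-carboxylate, via aldehyde 15 (not isolated)
Conditions: Dess–Martin periodinane, pyridine, CH2Cl2, 0 °C → rt; then 4, rt
Reagents that add atoms: none
Why: Dess–Martin oxidation followed by in-flask Wittig reaction with stabilised ylide 4 adds C1 and C8a and attaches auxiliary 1 in one operation; no stereocentre is α to the aldehyde.

Step 9
Reactants: 16 methyl 5-[(2E,5S,6S)-1-[(S)-4-benzyl-2-oxooxazolidin-3-yl]-6,10-dimethyl-1-oxoundeca-2,9-dien-5-yl]furan-3-carboxylate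
Product: 17 methyl 5-[(5S,6S)-1-[(S)-4-benzyl-2-oxooxazolidin-3-yl]-6,10-dimethyl-1-oxoundec-9-en-5-yl]furan-3-carboxylate
Conditions: Cu(OAc)2·H2O (5 mol %), 1,2-bis(diphenylphosphino)benzene (5 mol %), MeSiH(OMe)2, t-BuOH, toluene, rt
Reagents that add atoms: none
Why: Phosphine-ligated copper hydride conjugate reduction delivers hydride only to the polarised enoyl C=C; the isolated trisubstituted alkene, the furan and its ester are not substrates, and t-BuOH protonates the enolate.

Step 10
Reactants: 17 methyl 5-[(5S,6S)-1-[(S)-4-benzyl-2-oxooxazolidin-3-yl]-6,10-dimethyl-1-oxoundec-9-en-5-yl]furan-3-carboxylate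
Product: 18 methyl 5-[(2R,5S,6S)-1-[(S)-4-benzyl-2-oxooxazolidin-3-yl]-2-(dimethoxymethyl)-6,10-dimethyl-1-oxoundec-9-en-5-yl]furan-3-carboxylate
Conditions: TiCl4, i-Pr2NEt, CH2Cl2, 0 °C; then HC(OMe)3, 0 °C
Reagents that add atoms: trimethyl orthoformate, COC(OC)OC
Why: Soft enolisation gives the chelated Z-titanium enolate, which is alkylated by the dimethoxycarbenium ion on the face opposite the benzyl group (auxiliary-controlled titanium enolate alkylation). This sets C1; the (2R) centre becomes (R)-C1 once the acyl carbon is the CH2O carbon and the acetal carbon is C8a.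

Step 11
Reactants: 18 methyl 5-[(2R,5S,6S)-1-[(S)-4-benzyl-2-oxooxazolidin-3-yl]-2-(dimethoxymethyl)-6,10-dimethyl-1-oxoundec-9-en-5-yl]furan-3-carboxylate
Product: 19 methyl 5-[(2S,5S,6S)-2-(dimethoxymethyl)-1-hydroxy-6,10-dimethylundec-9-en-5-yl]furan-3-carboxylate
Conditions: NaBH4, THF/H2O, rt
Reagents that add atoms: none
Why: Reductive removal of the auxiliary as in step 7; the acetal and the furoate ester are stable to borohydride and the α-centre is not epimerised under these non-basic conditions.

Step 12
Reactants: 19 methyl 5-[(2S,5S,6S)-2-(dimethoxymethyl)-1-hydroxy-6,10-dimethylundec-9-en-5-yl]furan-3-carboxylate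
Product: 20 methyl 5-[(2S,5S,6S)-1-[(tert-butyldimethylsilyl)oxy]-2-(dimethoxymethyl)-6,10-dimethylundec-9-en-5-yl]furan-3-carboxylate
Conditions: TBSCl, imidazole, DMF, rt
Reagents that add atoms: tert-butyldimethylsilyl chloride, CC(C)(C)[Si](C)(C)Cl
Why: Standard silylation of a primary alcohol; the silyl ether keeps the CH2O arm distinct from the future alkyne arm through the base and gold steps.

Step 13
Reactants: 20 methyl 5-[(2S,5S,6S)-1-[(tert-butyldimethylsilyl)oxy]-2-(dimethoxymethyl)-6,10-dimethylundec-9-en-5-yl]furan-3-carboxylate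
Product: 21 methyl 5-[(2S,5S,6S)-2-{[(tert-butyldimethylsilyl)oxy]methyl}-6,10-dimethyl-1-oxoundec-9-en-5-yl]furan-3-carboxylate
Conditions: Et3SiOTf, 2,4,6-collidine, CH2Cl2, 0 °C; then H2O
Reagents that add atoms: water, O
Why: Silyl triflate and a hindered pyridine convert an aldehyde dimethyl acetal into a pyridinium adduct that water hydrolyses to the aldehyde under essentially neutral conditions, which spares the primary silyl ether, the alkene and the C1 centre; the aldehyde is used at once.

Step 14
Reactants: 21 methyl 5-[(2S,5S,6S)-2-{[(tert-butyldimethylsilyl)oxy]methyl}-6,10-dimethyl-1-oxoundec-9-en-5-yl]furan-3-carboxylate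
Product: 22 methyl 5-[(3R,6S,7S)-3-{[(tert-butyldimethylsilyl)oxy]methyl}-7,11-dimethyldodec-10-en-1-yn-6-yl]furan-3-carboxylate
Conditions: dimethyl (1-diazo-2-oxopropyl)phosphonate, K2CO3, MeOH, 0 °C → rt
Reagents that add atoms: dimethyl (1-diazo-2-oxopropyl)phosphonate, COP(=O)(OC)C(=[N+]=[N-])C(C)=O
Why: Ohira–Bestmann homologation adds C8 and gives the terminal alkyne; the methyl ester is degenerate toward methoxide, and α-branched β-silyloxy aldehydes of this kind are routinely homologated this way when kept cold.

Step 15
Reactants: 22 methyl 5-[(3R,6S,7S)-3-{[(tert-butyldimethylsilyl)oxy]methyl}-7,11-dimethyldodec-10-en-1-yn-6-yl]furan-3-carboxylate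
Product: 24 methyl (1R,4S)-1-{[(tert-butyldimethylsilyl)oxy]methyl}-8-hydroxy-4-[(2S)-6-methylhept-5-en-2-yl]-1,2,3,4-tetrahydronaphthalene-6-carboxylate, via arene oxide 23 (not isolated)
Conditions: (Ph3P)AuNTf2 (5 mol %), CH2Cl2 (0.02 M), 4 Å MS, rt → 40 °C
Reagents that add atoms: none
Why: The cationic monovalent gold centre binds the terminal alkyne and the furan attacks it through its substituted α-carbon (C4a) in a 6-exo-dig mode, which closes ring B by the C4a–C8a bond and leaves a cyclopropyl gold carbene centred on C8. Opening of the furan C–O bond gives a (Z)-dienal gold carbene, whose aldehyde oxygen adds to the carbene carbon to give an oxepine, and 6π-electrocyclisation of the oxepine forms the C7–C8 bond of ring A as arene oxide 23. Opening of the epoxide and loss of the C8 proton give the phenol, so the furan oxygen ends on the former terminal alkyne carbon. The closest known reaction type is the gold-catalysed cycloisomerisation of ω-alkynylfurans to phenols, applied here to an ester-bearing and therefore less nucleophilic furan and a four-carbon tether, for which the electrophilic phosphine–gold triflimide is chosen. No stereocentre is created: C1, C4 and C11 are spectators and the two epoxide carbons of 23 become sp2. Chemoselectivity should hold because the furan is the only π-nucleophile that reaches the alkyne through a six-membered transition state (the side-chain alkene would need a nine- or ten-membered one, the hindered silyl ether oxygen a strained 5-endo closure). Regioselectivity of the epoxide opening should be secured by the C6 ester: cleaving C7–O spreads the charge over C7, C5 and C8a, whereas cleaving C8–O would place it on the ester-bearing C6. Dilution and molecular sieves are there to suppress alkyne hydration and oligomerisation.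

Step 16
Reactants: 24 methyl (1R,4S)-1-{[(tert-butyldimethylsilyl)oxy]methyl}-8-hydroxy-4-[(2S)-6-methylhept-5-en-2-yl]-1,2,3,4-tetrahydronaphthalene-6-carboxylate
Product: 26 (1R,4S)-8-hydroxy-1-(hydroxymethyl)-4-[(2S)-6-methylhept-5-en-2-yl]-1,2,3,4-tetrahydronaphthalene-6-carboxylic acid, via desilylated methyl ester 25 (not isolated)
Conditions: Bu4NF, THF, rt; then LiOH, MeOH/H2O, 45 °C; aq. HCl to pH 3 at work-up
Reagents that add atoms: lithium hydroxide, [Li+].[OH-]
Why: Fluoride cleaves the Si–O bond and hydroxide saponifies the aryl methyl ester in the same basic medium, so the alkene sees acid only briefly at work-up.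

Step 17
Reactants: 26 (1R,4S)-8-hydroxy-1-(hydroxymethyl)-4-[(2S)-6-methylhept-5-en-2-yl]-1,2,3,4-tetrahydronaphthalene-6-carboxylic acid
Product: 28 (1R,4S)-8-acetoxy-1-(acetoxymethyl)-4-[(2S)-6-methylhept-5-en-2-yl]-1,2,3,4-tetrahydronaphthalene-6-carboxylic acid, via mixed anhydride 27 (not isolated)
Conditions: Ac2O (excess), pyridine, rt; then H2O, THF, rt
Reagents that add atoms: acetic anhydride, CC(=O)OC(C)=O
Why: Exhaustive acetylation covers both hydroxyls and turns the acid into an acetic mixed anhydride, which aqueous pyridine hydrolyses at the more electrophilic acetyl carbonyl to return the free acid.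

Step 18
Reactants: 28 (1R,4S)-8-acetoxy-1-(acetoxymethyl)-4-[(2S)-6-methylhept-5-en-2-yl]-1,2,3,4-tetrahydronaphthalene-6-carboxylic acid
Product: 29 (1R,4S)-1-(acetoxymethyl)-8-hydroxy-4-[(2S)-6-methylhept-5-en-2-yl]-1,2,3,4-tetrahydronaphthalene-6-carboxylic acid
Conditions: NH4OAc, MeOH/H2O, rt
Reagents that add atoms: none
Why: Selective methanolysis of the aryl acetate, which has the better leaving group and is far more electrophilic than the alkyl acetate under these near-neutral conditions; the alkyl acetate is also the thermodynamically preferred site should acetyl migrate.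

## Compound list

1 | (S)-4-benzyloxazolidin-2-one | O=C1N[C@@H](Cc2ccccc2)CO1 | starting material
1a | 4-benzyloxazolidin-2-one, whichever enantiomer leads to the required C4 centre in step 6 (configuration of the auxiliary not encoded in the SMILES of 1a, 4a, 10, 13 and F8–F11) | O=C1NC(Cc2ccccc2)CO1 | starting material
2 | (S)-4-benzyl-3-(2-bromoacetyl)oxazolidin-2-one | O=C1OC[C@H](Cc2ccccc2)N1C(=O)CBr | intermediate
3 | {2-[(S)-4-benzyl-2-oxooxazolidin-3-yl]-2-oxoethyl}triphenylphosphonium bromide | O=C1OC[C@H](Cc2ccccc2)N1C(=O)C[P+](c1ccccc1)(c1ccccc1)c1ccccc1.[Br-] | intermediate (not isolated)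
4 | (S)-4-benzyl-3-[(triphenylphosphoranylidene)acetyl]oxazolidin-2-one | O=C1OC[C@H](Cc2ccccc2)N1C(=O)C=P(c1ccccc1)(c1ccccc1)c1ccccc1 | intermediate
4a | 4-benzyl-3-[(triphenylphosphoranylidene)acetyl]oxazolidin-2-one (single enantiomer, made from 1a as in steps 1 and 2) | O=C1OCC(Cc2ccccc2)N1C(=O)C=P(c1ccccc1)(c1ccccc1)c1ccccc1 | intermediate
5 | (S)-citronellal, (3S)-3,7-dimethyloct-6-enal | O=CC[C@@H](C)CCC=C(C)C | starting material
6 | (2R,3S)-3,7-dimethyl-2-[(phenylamino)oxy]oct-6-enal | O=C[C@H](ONc1ccccc1)[C@@H](C)CCC=C(C)C | intermediate (not isolated)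
7 | (2R,3S)-3,7-dimethyl-2-[(phenylamino)oxy]oct-6-en-1-ol | OC[C@H](ONc1ccccc1)[C@@H](C)CCC=C(C)C | intermediate
8 | (2R,3S)-3,7-dimethyloct-6-ene-1,2-diol | OC[C@H](O)[C@@H](C)CCC=C(C)C | intermediate
9 | (S)-2,6-dimethylhept-5-enal | O=C[C@@H](C)CCC=C(C)C | intermediate (not isolated)
10 | 4-benzyl-3-[(2E,4S)-4,8-dimethylnona-2,7-dienoyl]oxazolidin-2-one | O=C1OCC(Cc2ccccc2)N1C(=O)/C=C/[C@@H](C)CCC=C(C)C | intermediate
11 | methyl 5-bromofuran-3-carboxylate | COC(=O)c1coc(Br)c1 | starting material
12 | [4-(methoxycarbonyl)furan-2-yl]magnesium chloride (LiCl complex) | COC(=O)c1coc([Mg]Cl)c1 | intermediate (not isolated)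
13 | methyl 5-[(3S,4S)-1-(4-benzyl-2-oxooxazolidin-3-yl)-4,8-dimethyl-1-oxonon-7-en-3-yl]furan-3-carboxylate | O=C1OCC(Cc2ccccc2)N1C(=O)C[C@@H]([C@@H](C)CCC=C(C)C)c1cc(C(=O)OC)co1 | intermediate
14 | methyl 5-[(3S,4S)-1-hydroxy-4,8-dimethylnon-7-en-3-yl]furan-3-carboxylate | OCC[C@@H]([C@@H](C)CCC=C(C)C)c1cc(C(=O)OC)co1 | intermediate
15 | methyl 5-[(3S,4S)-4,8-dimethyl-1-oxonon-7-en-3-yl]furan-3-carboxylate | O=CC[C@@H]([C@@H](C)CCC=C(C)C)c1cc(C(=O)OC)co1 | intermediate (not isolated)
16 | methyl 5-[(2E,5S,6S)-1-[(S)-4-benzyl-2-oxooxazolidin-3-yl]-6,10-dimethyl-1-oxoundeca-2,9-dien-5-yl]furan-3-carboxylate | O=C1OC[C@H](Cc2ccccc2)N1C(=O)/C=C/C[C@@H]([C@@H](C)CCC=C(C)C)c1cc(C(=O)OC)co1 | intermediate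
17 | methyl 5-[(5S,6S)-1-[(S)-4-benzyl-2-oxooxazolidin-3-yl]-6,10-dimethyl-1-oxoundec-9-en-5-yl]furan-3-carboxylate | O=C1OC[C@H](Cc2ccccc2)N1C(=O)CCC[C@@H]([C@@H](C)CCC=C(C)C)c1cc(C(=O)OC)co1 | intermediate
18 | methyl 5-[(2R,5S,6S)-1-[(S)-4-benzyl-2-oxooxazolidin-3-yl]-2-(dimethoxymethyl)-6,10-dimethyl-1-oxoundec-9-en-5-yl]furan-3-carboxylate | O=C1OC[C@H](Cc2ccccc2)N1C(=O)[C@@H](C(OC)OC)CC[C@@H]([C@@H](C)CCC=C(C)C)c1cc(C(=O)OC)co1 | intermediate
19 | methyl 5-[(2S,5S,6S)-2-(dimethoxymethyl)-1-hydroxy-6,10-dimethylundec-9-en-5-yl]furan-3-carboxylate | OC[C@@H](C(OC)OC)CC[C@@H]([C@@H](C)CCC=C(C)C)c1cc(C(=O)OC)co1 | intermediate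
20 | methyl 5-[(2S,5S,6S)-1-[(tert-butyldimethylsilyl)oxy]-2-(dimethoxymethyl)-6,10-dimethylundec-9-en-5-yl]furan-3-carboxylate | CC(C)(C)[Si](C)(C)OC[C@@H](C(OC)OC)CC[C@@H]([C@@H](C)CCC=C(C)C)c1cc(C(=O)OC)co1 | intermediate
21 | methyl 5-[(2S,5S,6S)-2-{[(tert-butyldimethylsilyl)oxy]methyl}-6,10-dimethyl-1-oxoundec-9-en-5-yl]furan-3-carboxylate | CC(C)(C)[Si](C)(C)OC[C@@H](C=O)CC[C@@H]([C@@H](C)CCC=C(C)C)c1cc(C(=O)OC)co1 | intermediate
22 | methyl 5-[(3R,6S,7S)-3-{[(tert-butyldimethylsilyl)oxy]methyl}-7,11-dimethyldodec-10-en-1-yn-6-yl]furan-3-carboxylate | CC(C)(C)[Si](C)(C)OC[C@@H](C#C)CC[C@@H]([C@@H](C)CCC=C(C)C)c1cc(C(=O)OC)co1 | intermediate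
23 | methyl (4S,7R)-7-{[(tert-butyldimethylsilyl)oxy]methyl}-4-[(2S)-6-methylhept-5-en-2-yl]-1a,4,5,6,7,7b-hexahydronaphtho[1,2-b]oxirene-2-carboxylate (the C7–C8 arene oxide, epoxide configuration not controlled, in equilibrium with its oxepine) | CC(C)(C)[Si](C)(C)OC[C@@H]1CC[C@@H]([C@@H](C)CCC=C(C)C)C2=C1C1OC1C(C(=O)OC)=C2 | intermediate (not isolated)
24 | methyl (1R,4S)-1-{[(tert-butyldimethylsilyl)oxy]methyl}-8-hydroxy-4-[(2S)-6-methylhept-5-en-2-yl]-1,2,3,4-tetrahydronaphthalene-6-carboxylate | CC(C)(C)[Si](C)(C)OC[C@@H]1CC[C@@H]([C@@H](C)CCC=C(C)C)c2cc(C(=O)OC)cc(O)c21 | intermediate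
25 | methyl (1R,4S)-8-hydroxy-1-(hydroxymethyl)-4-[(2S)-6-methylhept-5-en-2-yl]-1,2,3,4-tetrahydronaphthalene-6-carboxylate | OC[C@@H]1CC[C@@H]([C@@H](C)CCC=C(C)C)c2cc(C(=O)OC)cc(O)c21 | intermediate (not isolated)
26 | (1R,4S)-8-hydroxy-1-(hydroxymethyl)-4-[(2S)-6-methylhept-5-en-2-yl]-1,2,3,4-tetrahydronaphthalene-6-carboxylic acid | OC[C@@H]1CC[C@@H]([C@@H](C)CCC=C(C)C)c2cc(C(=O)O)cc(O)c21 | intermediate
27 | acetic (1R,4S)-8-acetoxy-1-(acetoxymethyl)-4-[(2S)-6-methylhept-5-en-2-yl]-1,2,3,4-tetrahydronaphthalene-6-carboxylic anhydride | CC(=O)OC[C@@H]1CC[C@@H]([C@@H](C)CCC=C(C)C)c2cc(C(=O)OC(C)=O)cc(OC(C)=O)c21 | intermediate (not isolated)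
28 | (1R,4S)-8-acetoxy-1-(acetoxymethyl)-4-[(2S)-6-methylhept-5-en-2-yl]-1,2,3,4-tetrahydronaphthalene-6-carboxylic acid | CC(=O)OC[C@@H]1CC[C@@H]([C@@H](C)CCC=C(C)C)c2cc(C(=O)O)cc(OC(C)=O)c21 | intermediate
29 | (1R,4S)-1-(acetoxymethyl)-8-hydroxy-4-[(2S)-6-methylhept-5-en-2-yl]-1,2,3,4-tetrahydronaphthalene-6-carboxylic acid | CC(=O)OC[C@@H]1CC[C@@H]([C@@H](C)CCC=C(C)C)c2cc(C(=O)O)cc(O)c21 | target

## Step count and least certain steps

Total: 18 steps (2 for ylide 4, 16 in the main line; the preparation of 4a is not counted separately). Longest linear sequence: 16 steps, from (S)-citronellal 5 to 29 (steps 3–18).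

Step 15 (key step). The most likely failure is that the ester-deactivated furan attacks the gold-bound alkyne too slowly, so that alkyne hydration, oligomerisation or 5-endo attack by the silyl ether oxygen takes over; less likely, the arene oxide opens toward C7. A bulkier, more electrophilic phosphine or carbene ligand on gold is the first adjustment. The fallback sets out from 22 and returns at 26, and takes the ester out of conjugation before the cyclisation. Reduction of 22 with i-Bu2AlH at −78 °C gives the furylmethanol F1, and TBSCl/imidazole gives the bis-silyl ether F2, whose furan is as electron-rich as in the classical substrates of this cycloisomerisation. (Ph3P)AuNTf2 should then give the phenol F3; the hydroxyl position would have to be confirmed, since it then rests on the inherent preference of the reaction for the carbon next to the alkyne-derived fusion carbon. Bu4NF removes both silyl groups to give the triol F4, MnO2 oxidises only the benzylic alcohol to the aldehyde F5, and NaClO2/NaH2PO4/2-methylbut-2-ene (Pinnick oxidation) gives acid 26.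

Step 6. Transfer of the electron-poor furyl group from copper to the hindered β-carbon may be sluggish, with competing attack of the Grignard reagent on ester or imide carbonyls and eroded face selection. The fallback sets out from 11 (with 10) and returns at 13, and uses an ester-free, more nucleophilic furyl group, restoring the ester by oxidation. i-Bu2AlH reduces 11 to (5-bromofuran-3-yl)methanol F6, and TBSCl/imidazole gives the silyl ether F7. Bromine–lithium exchange with n-BuLi at −78 °C, transmetalation with MgBr2·OEt2 and CuBr·SMe2, and addition to 10 give the adduct F8 under the same auxiliary control. HF·pyridine gives the furylmethanol F9, MnO2 the furaldehyde F10, NaClO2 the acid F11, and Me3SiCHN2 in MeOH the methyl ester 13.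

Step 10. Under TiCl4 the dimethoxycarbenium ion may be captured by the trisubstituted alkene or by the free α-position of the furan, or enolisation may be incomplete because the furoate ester competes for the Lewis acid. The fallback sets out from 17 and returns at 21, and is a base-mediated alkylation without Lewis acid. NaN(SiMe3)2 at −78 °C and 4-methoxybenzyl chloromethyl ether give the alkoxymethyl imide F12 with the same facial sense. NaBH4 gives the alcohol F13, TBSCl the silyl ether F14, DDQ removes the 4-methoxybenzyl group to give the alcohol F15, and Dess–Martin oxidation gives aldehyde 21.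

Step 14. In basic methanol the α-branched aldehyde may epimerise at C1 by enolisation, or lose silanol by β-elimination, before the diazophosphonate anion adds. The fallback sets out from 21 and returns at 22, and uses olefination and elimination under aprotic conditions. The ylide from (iodomethyl)triphenylphosphonium iodide and NaN(SiMe3)2 at −78 °C converts 21 into the (Z)-vinyl iodide F16 (Stork–Zhao olefination), and a further equivalent of NaN(SiMe3)2 brings about anti-elimination of HI to give 22.

Step 18 (with step 17). Discrimination between the aryl and the alkyl acetate may be incomplete, or the acetyl group may move between the peri-related oxygens. The fallback sets out from 26 and returns at 29, and is a selective acylation instead of a selective deacylation: Candida antarctica lipase B and vinyl acetate acetylate the aliphatic primary alcohol of 26 and leave the phenol and the acid alone. No new compound is made.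

## Further compounds

F1 | step 15 | {5-[(3R,6S,7S)-3-{[(tert-butyldimethylsilyl)oxy]methyl}-7,11-dimethyldodec-10-en-1-yn-6-yl]furan-3-yl}methanol | CC(C)(C)[Si](C)(C)OC[C@@H](C#C)CC[C@@H]([C@@H](C)CCC=C(C)C)c1cc(CO)co1
F2 | step 15 | tert-butyl({5-[(3R,6S,7S)-3-{[(tert-butyldimethylsilyl)oxy]methyl}-7,11-dimethyldodec-10-en-1-yn-6-yl]furan-3-yl}methoxy)dimethylsilane | CC(C)(C)[Si](C)(C)OC[C@@H](C#C)CC[C@@H]([C@@H](C)CCC=C(C)C)c1cc(CO[Si](C)(C)C(C)(C)C)co1
F3 | step 15 | (5S,8R)-3,8-bis{[(tert-butyldimethylsilyl)oxy]methyl}-5-[(2S)-6-methylhept-5-en-2-yl]-5,6,7,8-tetrahydronaphthalen-1-ol | CC(C)(C)[Si](C)(C)OC[C@@H]1CC[C@@H]([C@@H](C)CCC=C(C)C)c2cc(CO[Si](C)(C)C(C)(C)C)cc(O)c21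
F4 | step 15 | (5S,8R)-3,8-bis(hydroxymethyl)-5-[(2S)-6-methylhept-5-en-2-yl]-5,6,7,8-tetrahydronaphthalen-1-ol | OC[C@@H]1CC[C@@H]([C@@H](C)CCC=C(C)C)c2cc(CO)cc(O)c21
F5 | step 15 | (1R,4S)-8-hydroxy-1-(hydroxymethyl)-4-[(2S)-6-methylhept-5-en-2-yl]-1,2,3,4-tetrahydronaphthalene-6-carbaldehyde | OC[C@@H]1CC[C@@H]([C@@H](C)CCC=C(C)C)c2cc(C=O)cc(O)c21
F6 | step 6 | (5-bromofuran-3-yl)methanol | OCc1coc(Br)c1
F7 | step 6 | [(5-bromofuran-3-yl)methoxy](tert-butyl)dimethylsilane | CC(C)(C)[Si](C)(C)OCc1coc(Br)c1
F8 | step 6 | 4-benzyl-3-[(3S,4S)-3-(4-{[(tert-butyldimethylsilyl)oxy]methyl}furan-2-yl)-4,8-dimethylnon-7-enoyl]oxazolidin-2-one | O=C1OCC(Cc2ccccc2)N1C(=O)C[C@@H]([C@@H](C)CCC=C(C)C)c1cc(CO[Si](C)(C)C(C)(C)C)co1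
F9 | step 6 | 4-benzyl-3-[(3S,4S)-3-[4-(hydroxymethyl)furan-2-yl]-4,8-dimethylnon-7-enoyl]oxazolidin-2-one | O=C1OCC(Cc2ccccc2)N1C(=O)C[C@@H]([C@@H](C)CCC=C(C)C)c1cc(CO)co1
F10 | step 6 | 4-benzyl-3-[(3S,4S)-3-(4-formylfuran-2-yl)-4,8-dimethylnon-7-enoyl]oxazolidin-2-one | O=C1OCC(Cc2ccccc2)N1C(=O)C[C@@H]([C@@H](C)CCC=C(C)C)c1cc(C=O)co1
F11 | step 6 | 5-[(3S,4S)-1-(4-benzyl-2-oxooxazolidin-3-yl)-4,8-dimethyl-1-oxonon-7-en-3-yl]furan-3-carboxylic acid | O=C1OCC(Cc2ccccc2)N1C(=O)C[C@@H]([C@@H](C)CCC=C(C)C)c1cc(C(=O)O)co1
F12 | step 10 | methyl 5-[(2R,5S,6S)-1-[(S)-4-benzyl-2-oxooxazolidin-3-yl]-2-{[(4-methoxybenzyl)oxy]methyl}-6,10-dimethyl-1-oxoundec-9-en-5-yl]furan-3-carboxylate | O=C1OC[C@H](Cc2ccccc2)N1C(=O)[C@@H](COCc1ccc(OC)cc1)CC[C@@H]([C@@H](C)CCC=C(C)C)c1cc(C(=O)OC)co1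
F13 | step 10 | methyl 5-[(2S,5S,6S)-1-hydroxy-2-{[(4-methoxybenzyl)oxy]methyl}-6,10-dimethylundec-9-en-5-yl]furan-3-carboxylate | OC[C@@H](COCc1ccc(OC)cc1)CC[C@@H]([C@@H](C)CCC=C(C)C)c1cc(C(=O)OC)co1
F14 | step 10 | methyl 5-[(2R,5S,6S)-1-[(tert-butyldimethylsilyl)oxy]-2-{[(4-methoxybenzyl)oxy]methyl}-6,10-dimethylundec-9-en-5-yl]furan-3-carboxylate | CC(C)(C)[Si](C)(C)OC[C@@H](COCc1ccc(OC)cc1)CC[C@@H]([C@@H](C)CCC=C(C)C)c1cc(C(=O)OC)co1
F15 | step 10 | methyl 5-[(2R,5S,6S)-1-[(tert-butyldimethylsilyl)oxy]-2-(hydroxymethyl)-6,10-dimethylundec-9-en-5-yl]furan-3-carboxylate | CC(C)(C)[Si](C)(C)OC[C@@H](CO)CC[C@@H]([C@@H](C)CCC=C(C)C)c1cc(C(=O)OC)co1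
F16 | step 14 | methyl 5-[(1Z,3R,6S,7S)-3-{[(tert-butyldimethylsilyl)oxy]methyl}-1-iodo-7,11-dimethyldodeca-1,10-dien-6-yl]furan-3-carboxylate | CC(C)(C)[Si](C)(C)OC[C@@H](/C=C\I)CC[C@@H]([C@@H](C)CCC=C(C)C)c1cc(C(=O)OC)co1
F0 | step 18 | none | none
A1 | alternative 1 | tert-butyl{[(2R)-4-bromo-2-{2-(methoxymethoxy)-6-[(1E)-prop-1-en-1-yl]phenyl}butyl]oxy}dimethylsilane | CC(C)(C)[Si](C)(C)OC[C@H](CCBr)c1c(OCOC)cccc1/C=C/C
A2 | alternative 1 | tert-butyl{[(1R,4S)-8-(methoxymethoxy)-4-[(1R)-1-(4,4,5,5-tetramethyl-1,3,2-dioxaborolan-2-yl)ethyl]-1,2,3,4-tetrahydronaphthalen-1-yl]methoxy}dimethylsilane | CC(C)(C)[Si](C)(C)OC[C@@H]1CC[C@@H]([C@@H](C)B2OC(C)(C)C(C)(C)O2)c2cccc(OCOC)c21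
A3 | alternative 2 | (5S,6S)-5-(3-methoxyphenyl)-6,10-dimethylundec-9-enal | O=CCCC[C@@H]([C@@H](C)CCC=C(C)C)c1cccc(OC)c1
A4 | alternative 2 | (1R,4S)-8-methoxy-4-[(2S)-6-methylhept-5-en-2-yl]-1,2,3,4-tetrahydronaphthalene-1-carbaldehyde | O=C[C@@H]1CC[C@@H]([C@@H](C)CCC=C(C)C)c2cccc(OC)c21
A5 | alternative 3 | methyl 10-oxo-1-[(2S)-6-methylhept-5-en-2-yl]-4-{[(triisopropylsilyl)oxy]methyl}spiro[4.5]deca-6,8-diene-8-carboxylate (ring stereocentres as in the SMILES, spiro centre unassigned) | CC(C)[Si](C(C)C)(C(C)C)OC[C@@H]1CC[C@@H]([C@@H](C)CCC=C(C)C)C12C=CC(C(=O)OC)=CC2=O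
A6 | alternative 3 | methyl (1R,4S)-8-hydroxy-4-[(2S)-6-methylhept-5-en-2-yl]-1-{[(triisopropylsilyl)oxy]methyl}-1,2,3,4-tetrahydronaphthalene-6-carboxylate | CC(C)[Si](C(C)C)(C(C)C)OC[C@@H]1CC[C@@H]([C@@H](C)CCC=C(C)C)c2cc(C(=O)OC)cc(O)c21
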